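**Retrosynthetic overview** (isoflavan numbering: ring C = O1, C2, C3, C4, C4a, C8a; ring A = C4a to C8a; ring B = C1′ to C6′)
1. The last events are desilylation and, before it, an aromatic Claisen shift of a 4′-O-prenyl ether, which places the 1,1-dimethylallyl group on C5′.
2. The key disconnection is C4–C4a of ring C. It leads back to an achiral, open 2-arylallyl aryl ether with Br on C4a; one flask runs an asymmetric cobalt hydroboration of C3=C4 and then a B-alkyl Suzuki–Miyaura closure.
3. Enabling feature: the only stereocentre, C3, is a C–H carbon that bears ring B and lies β to the new bond. C4 is a bare CH2, and C8 is alkylated, so C4a is the one ortho carbon of O1 left to carry Br. C3=C4 can therefore be a 1,1-disubstituted styrene whose anti-Markovnikov hydrometalation sets C3 and arms C4 at once.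
4. O1–C2 comes from a Mitsunobu coupling. Ring A grows from cyclohexane-1,3-dione (its C2 becomes C8) and acrylic acid, and is aromatised to a dihydrocoumarin whose lactone masks O7 and the side chain until MeMgBr opens it.
5. Order of rings: ring A (saturated, then aromatised), ring B bought, ring C last.

Key step: step 11

Remark: the target as drawn is the (3R)-isoflavan. Which antipode of the oxazoline ligand gives (3R) is inferred from α-alkylstyrenes, and the antipode that does so is the one meant.

Step 1
Reactants: 1 cyclohexane-1,3-dione; 2 acrylic acid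
Product: 4 3,4,7,8-tetrahydro-2H-chromene-2,5(6H)-dione, via Michael adduct acid 3 (not isolated)
Conditions: neat, hydroquinone (trace), 135 °C, water distilled off
Reagents that add atoms: none
Why: Michael addition of the doubly activated C2 of the dione to acrylic acid, followed by dehydrative enol lactonisation, should fix the three-carbon chain on the future C8 and acylate one of the two equivalent oxygens.

Step 2
Reactants: 4 3,4,7,8-tetrahydro-2H-chromene-2,5(6H)-dione
Product: 5 5-hydroxychroman-2-one
Conditions: Pd/C (10 wt % Pd), diglyme, reflux, N2 sweep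
Reagents that add atoms: none
Why: Catalytic dehydrogenative aromatisation of the cyclohexenone ring is driven by the gain of aromaticity and should leave a resorcinol whose O7 stays in the lactone while the future O1 is a free phenol.

Step 3
Reactants: 5 5-hydroxychroman-2-one
Product: 6 6-bromo-5-hydroxychroman-2-one
Conditions: NBS (1.0 equiv), i-Pr2NH (10 mol %), CH2Cl2, 0 °C
Reagents that add atoms: N-bromosuccinimide, O=C1CCC(=O)N1Br
Why: Amine-mediated ortho-selective electrophilic aromatic bromination delivers bromine to the open ortho position of a 2-substituted phenol, here also para to the lactone oxygen, which is the future C4a.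

Step 4
Reactants: 7 1-(2,4-dihydroxyphenyl)ethanone; 8 1-bromo-3-methylbut-2-ene
Product: 9 1-[2-hydroxy-4-(3-methylbut-2-enyloxy)phenyl]ethanone
Conditions: K2CO3, acetone, reflux
Reagents that add atoms: none
Why: Williamson ether synthesis should take only the 4-hydroxyl, because the 2-hydroxyl is hydrogen-bonded to the ketone and much less nucleophilic.

Step 5
Reactants: 9 1-[2-hydroxy-4-(3-methylbut-2-enyloxy)phenyl]ethanone
Product: 10 1-[4-(3-methylbut-2-enyloxy)-2-(triisopropylsilyloxy)phenyl]ethanone
Conditions: NaH, then i-Pr3SiCl, THF, 0 °C to rt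
Reagents that add atoms: chlorotriisopropylsilane, CC(C)[Si](Cl)(C(C)C)C(C)C
Why: O-Silylation of the sodium phenoxide gives a bulky, base-stable ether that later also shields C3′.

Step 6
Reactants: 10 1-[4-(3-methylbut-2-enyloxy)-2-(triisopropylsilyloxy)phenyl]ethanone
Product: 11 racemic 2-methyl-2-[4-(3-methylbut-2-enyloxy)-2-(triisopropylsilyloxy)phenyl]oxirane
Conditions: Me3SI, n-BuLi, THF, −10 °C to rt
Reagents that add atoms: trimethylsulfonium iodide, C[S+](C)C.[I-]
Why: In the Corey–Chaykovsky epoxidation the sulfonium ylide adds to the ketone and closes to the terminal epoxide; the new stereocentre is racemic and is erased in step 7.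

Step 7
Reactants: 11 racemic 2-methyl-2-[4-(3-methylbut-2-enyloxy)-2-(triisopropylsilyloxy)phenyl]oxirane
Product: 12 2-[4-(3-methylbut-2-enyloxy)-2-(triisopropylsilyloxy)phenyl]prop-2-en-1-ol
Conditions: LiN(i-Pr)2, THF, 0 °C to rt; H2O quench
Reagents that add atoms: none
Why: Base-induced isomerisation of an epoxide to an allylic alcohol (syn β-elimination) can only remove a proton from the methyl group, so it should give the 2-arylallyl alcohol.

Step 8
Reactants: 6 6-bromo-5-hydroxychroman-2-one; 12 2-[4-(3-methylbut-2-enyloxy)-2-(triisopropylsilyloxy)phenyl]prop-2-en-1-ol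
Product: 13 6-bromo-5-{2-[4-(3-methylbut-2-enyloxy)-2-(triisopropylsilyloxy)phenyl]allyloxy}chroman-2-one
Conditions: PPh3, DIAD, THF, 0 °C to rt
Reagents that add atoms: none
Why: Mitsunobu etherification joins the acidic ortho-bromophenol to the primary allylic alcohol under neutral conditions that spare the lactone, and direct and allylic displacement give the same product because the allyl unit is symmetric.

Step 9
Reactants: 13 6-bromo-5-{2-[4-(3-methylbut-2-enyloxy)-2-(triisopropylsilyloxy)phenyl]allyloxy}chroman-2-one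
Product: 15 4-bromo-2-(3-hydroxy-3-methylbutyl)-3-{2-[4-(3-methylbut-2-enyloxy)-2-(triisopropylsilyloxy)phenyl]allyloxy}phenol, via methyl ketone 14 (not isolated)
Conditions: MeMgBr (3.5 equiv), THF, 0 °C; aqueous work-up
Reagents that add atoms: methylmagnesium bromide, C[Mg]Br
Why: Double Grignard addition to the aryl lactone releases the tertiary carbinol and the C7 phenol, while the aryl bromide, the silyl ether and both alkenes are inert to MeMgBr at 0 °C.

Step 10
Reactants: 15 4-bromo-2-(3-hydroxy-3-methylbutyl)-3-{2-[4-(3-methylbut-2-enyloxy)-2-(triisopropylsilyloxy)phenyl]allyloxy}phenol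
Product: 17 [4-bromo-3-{2-[4-(3-methylbut-2-enyloxy)-2-(triisopropylsilyloxy)phenyl]allyloxy}-2-(3-methyl-3-triethylsilyloxybutyl)phenoxy]triisopropylsilane, via O7-TIPS tertiary alcohol 16 (not isolated)
Conditions: 2,6-lutidine, CH2Cl2, i-Pr3SiOTf (1.05 equiv), −40 to 0 °C; then Et3SiOTf (1.2 equiv), 0 °C
Reagents that add atoms: triisopropylsilyl triflate, CC(C)[Si](OS(=O)(=O)C(F)(F)F)(C(C)C)C(C)C; triethylsilyl triflate, CC[Si](CC)(CC)OS(=O)(=O)C(F)(F)F
Why: In this sequential O-silylation the bulky triisopropylsilyl triflate takes only the phenol and the smaller triethylsilyl triflate then caps the tertiary alcohol, so no acidic proton meets the metal hydride of step 11.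

Step 11
Reactants: 17 [4-bromo-3-{2-[4-(3-methylbut-2-enyloxy)-2-(triisopropylsilyloxy)phenyl]allyloxy}-2-(3-methyl-3-triethylsilyloxybutyl)phenoxy]triisopropylsilane
Product: 19 (3R)-3-[4-(3-methylbut-2-enyloxy)-2-(triisopropylsilyloxy)phenyl]-8-(3-methyl-3-triethylsilyloxybutyl)-7-(triisopropylsilyloxy)chroman, via primary pinacol boronate 18 (not isolated)
Conditions: stage 1: (L*)CoCl2 (3 mol %; L* = one enantiomer of 2-[6-(1-{(2,6-diisopropylphenyl)imino}ethyl)pyridin-2-yl]-4-isopropyl-4,5-dihydrooxazole), NaBHEt3 (9 mol %), HBpin (1.3 equiv), THF, rt, until the alkene is consumed; stage 2, same flask: Pd(OAc)2 (5 mol %), RuPhos (10 mol %), K3PO4 (3 equiv), toluene/H2O 10:1, 0.02 M, 80 °C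
Reagents that add atoms: pinacolborane, CC1(C)OBOC1(C)C (its boryl group stays only in 18; its hydrogen stays on C3)
Why: Stage 1 is an asymmetric anti-Markovnikov hydroboration: the cobalt hydride made from (L*)CoCl2 and NaBHEt3 inserts the 1,1-disubstituted alkene C3=C4 in the 1,2-sense, which puts H on C3 and the metal on the unhindered C4, and σ-bond metathesis with HBpin releases boronate 18. Stage 2 is an intramolecular B-alkyl Suzuki–Miyaura coupling: zerovalent palladium inserts into C4a–Br, base-assisted transmetalation hands over C4, and reductive elimination forms C4–C4a. The closest known reaction types are the cobalt-catalysed enantioselective hydroboration of α-substituted styrenes and the hydroboration/B-alkyl Suzuki ring closure of alkene-tethered aryl halides. Ring C (O1, C2, C3, C4, C4a, C8a) closes as a six-membered ring by C(sp3)–C(sp2) reductive elimination from a seven-membered oxapalladacycle. The stereocentre C3 is set in the insertion step, where the oxazoline of L* tells the flat ring B from the CH2OAr arm and so picks the alkene face, and it is not touched later because it is only β to boron and palladium and RuPhos favours reductive elimination over β-hydride elimination. The step needs the styrene-type alkene to react before the trisubstituted prenyl alkene (secured by sterics), boron on C4 and not C3 (secured by the fully substituted C3, which also avoids β-aryloxide loss) and no 5-exo Heck closure onto C3 (secured by adding palladium only after the alkene is consumed), while the alkyl group on C8 leaves C4a as the only ortho carbon that can carry the bromine.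

Step 12
Reactants: 19 (3R)-3-[4-(3-methylbut-2-enyloxy)-2-(triisopropylsilyloxy)phenyl]-8-(3-methyl-3-triethylsilyloxybutyl)-7-(triisopropylsilyloxy)chroman
Product: 21 4-[(3R)-8-(3-methyl-3-triethylsilyloxybutyl)-7-(triisopropylsilyloxy)chroman-3-yl]-2-(2-methylbut-3-en-2-yl)-5-(triisopropylsilyloxy)phenol, via ortho-dienone 20 (not isolated)
Conditions: PhNEt2, 190 °C, sealed tube, argon
Reagents that add atoms: none
Why: The aromatic Claisen rearrangement ([3,3]-sigmatropic shift, then tautomerisation) inverts the prenyl unit to the 1,1-dimethylallyl group and should go to C5′ because C3′ is walled in by the 2′-silyloxy group; C3 is not involved.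

Step 13
Reactants: 21 4-[(3R)-8-(3-methyl-3-triethylsilyloxybutyl)-7-(triisopropylsilyloxy)chroman-3-yl]-2-(2-methylbut-3-en-2-yl)-5-(triisopropylsilyloxy)phenol
Product: 22 (3R)-3-[2,4-dihydroxy-5-(2-methylbut-3-en-2-yl)phenyl]-8-(3-hydroxy-3-methylbutyl)chroman-7-ol
Conditions: n-Bu4NF (3.5 equiv), AcOH (3.5 equiv), THF, 0 °C to rt
Reagents that add atoms: none
Why: Fluoride-induced desilylation removes all three silyl groups under buffered, non-acidic conditions that should spare the tertiary alcohol, the 1,1-dimethylallyl phenol and C3.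

**Compound list**
1 | cyclohexane-1,3-dione | O=C1CCCC(=O)C1 | starting material
2 | acrylic acid | C=CC(=O)O | starting material
3 | 3-(2,6-dioxocyclohexyl)propanoic acid (not isolated) | O=C(O)CCC1C(=O)CCCC1=O | intermediate
4 | 3,4,7,8-tetrahydro-2H-chromene-2,5(6H)-dione | O=C1CCC2=C(CCCC2=O)O1 | intermediate
5 | 5-hydroxychroman-2-one | O=C1CCc2c(O)cccc2O1 | intermediate
6 | 6-bromo-5-hydroxychroman-2-one | O=C1CCc2c(O)c(Br)ccc2O1 | intermediate
7 | 1-(2,4-dihydroxyphenyl)ethanone | CC(=O)c1ccc(O)cc1O | starting material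
8 | 1-bromo-3-methylbut-2-ene (prenyl bromide) | CC(C)=CCBr | starting material
9 | 1-[2-hydroxy-4-(3-methylbut-2-enyloxy)phenyl]ethanone | CC(=O)c1ccc(OCC=C(C)C)cc1O | intermediate
10 | 1-[4-(3-methylbut-2-enyloxy)-2-(triisopropylsilyloxy)phenyl]ethanone | CC(=O)c1ccc(OCC=C(C)C)cc1O[Si](C(C)C)(C(C)C)C(C)C | intermediate
11 | racemic 2-methyl-2-[4-(3-methylbut-2-enyloxy)-2-(triisopropylsilyloxy)phenyl]oxirane | CC1(CO1)c1ccc(OCC=C(C)C)cc1O[Si](C(C)C)(C(C)C)C(C)C | intermediate
12 | 2-[4-(3-methylbut-2-enyloxy)-2-(triisopropylsilyloxy)phenyl]prop-2-en-1-ol | C=C(CO)c1ccc(OCC=C(C)C)cc1O[Si](C(C)C)(C(C)C)C(C)C | intermediate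
13 | 6-bromo-5-{2-[4-(3-methylbut-2-enyloxy)-2-(triisopropylsilyloxy)phenyl]allyloxy}chroman-2-one | C=C(COc1c(Br)ccc2OC(=O)CCc12)c1ccc(OCC=C(C)C)cc1O[Si](C(C)C)(C(C)C)C(C)C | intermediate
14 | 4-(3-bromo-6-hydroxy-2-{2-[4-(3-methylbut-2-enyloxy)-2-(triisopropylsilyloxy)phenyl]allyloxy}phenyl)butan-2-one (not isolated) | CC(=O)CCc1c(O)ccc(Br)c1OCC(=C)c1ccc(OCC=C(C)C)cc1O[Si](C(C)C)(C(C)C)C(C)C | intermediate
15 | 4-bromo-2-(3-hydroxy-3-methylbutyl)-3-{2-[4-(3-methylbut-2-enyloxy)-2-(triisopropylsilyloxy)phenyl]allyloxy}phenol | CC(C)(O)CCc1c(O)ccc(Br)c1OCC(=C)c1ccc(OCC=C(C)C)cc1O[Si](C(C)C)(C(C)C)C(C)C | intermediate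
16 | triisopropylsilyl ether of the phenol of 15, tertiary alcohol free (not isolated) | CC(C)(O)CCc1c(O[Si](C(C)C)(C(C)C)C(C)C)ccc(Br)c1OCC(=C)c1ccc(OCC=C(C)C)cc1O[Si](C(C)C)(C(C)C)C(C)C | intermediate
17 | [4-bromo-3-{2-[4-(3-methylbut-2-enyloxy)-2-(triisopropylsilyloxy)phenyl]allyloxy}-2-(3-methyl-3-triethylsilyloxybutyl)phenoxy]triisopropylsilane | CC[Si](CC)(CC)OC(C)(C)CCc1c(O[Si](C(C)C)(C(C)C)C(C)C)ccc(Br)c1OCC(=C)c1ccc(OCC=C(C)C)cc1O[Si](C(C)C)(C(C)C)C(C)C | intermediate
18 | (R)-pinacol boronate from anti-Markovnikov addition of H–Bpin to the alkene of 17: H on the aryl-bearing carbon, Bpin on the CH2 (not isolated) | CC(C)=CCOc1ccc([C@@H](CB2OC(C)(C)C(C)(C)O2)COc2c(Br)ccc(O[Si](C(C)C)(C(C)C)C(C)C)c2CCC(C)(C)O[Si](CC)(CC)CC)c(O[Si](C(C)C)(C(C)C)C(C)C)c1 | intermediate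
19 | (3R)-3-[4-(3-methylbut-2-enyloxy)-2-(triisopropylsilyloxy)phenyl]-8-(3-methyl-3-triethylsilyloxybutyl)-7-(triisopropylsilyloxy)chroman | CC(C)=CCOc1ccc([C@@H]2COc3c(ccc(O[Si](C(C)C)(C(C)C)C(C)C)c3CCC(C)(C)O[Si](CC)(CC)CC)C2)c(O[Si](C(C)C)(C(C)C)C(C)C)c1 | intermediate
20 | cyclohexa-2,4-dienone form of ring B with the 2-methylbut-3-en-2-yl group on the sp3 carbon C5′ (that centre undefined), (3R) in ring C (not isolated) | C=CC(C)(C)C1C=C([C@@H]2COc3c(ccc(O[Si](C(C)C)(C(C)C)C(C)C)c3CCC(C)(C)O[Si](CC)(CC)CC)C2)C(O[Si](C(C)C)(C(C)C)C(C)C)=CC1=O | intermediate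
21 | 4-[(3R)-8-(3-methyl-3-triethylsilyloxybutyl)-7-(triisopropylsilyloxy)chroman-3-yl]-2-(2-methylbut-3-en-2-yl)-5-(triisopropylsilyloxy)phenol | C=CC(C)(C)c1cc([C@@H]2COc3c(ccc(O[Si](C(C)C)(C(C)C)C(C)C)c3CCC(C)(C)O[Si](CC)(CC)CC)C2)c(O[Si](C(C)C)(C(C)C)C(C)C)cc1O | intermediate
22 | (3R)-3-[2,4-dihydroxy-5-(2-methylbut-3-en-2-yl)phenyl]-8-(3-hydroxy-3-methylbutyl)chroman-7-ol (CNP0420388.1) | C=CC(C)(C)c1cc([C@@H]2COc3c(ccc(O)c3CCC(C)(C)O)C2)c(O)cc1O | target

**Step count**
Total: 13 steps. Longest linear sequence: 10 steps (steps 4 to 13); the ring A branch (steps 1 to 3) joins at step 8.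

**Steps most likely to fail**
1. Step 11.
   - What may go wrong: transmetalation from the primary pinacol boronate may be slow. β-Hydride elimination, protodeboronation or ionisation of the prenyl ether by zerovalent palladium could then take over.
   - Fallback (ring closure by reductive cross-electrophile coupling instead of boron-to-palladium transfer): it sets out from 18, isolated after stage 1. NaBO3·4H2O in THF/H2O oxidises the C–B bond to the (S)-configured primary alcohol F1. An Appel reaction (I2, PPh3, imidazole, CH2Cl2, 0 °C) turns it into the (R)-configured primary iodide F2. NiBr2(dme) and 4,4′-di-tert-butyl-2,2′-bipyridine with Mn powder in DMA at high dilution then join C4 to C4a, and the route is rejoined at 19.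
2. Step 12.
   - What may go wrong: at 190 °C the free phenol formed may drive the abnormal Claisen isomerisation of the 1,1-dimethylallyl group, the ether may fragment with loss of isoprene, or some migration to C3′ may occur.
   - Fallback (deprotection first, sigmatropic step last, on the free polyphenol in a protic medium): it sets out from 19. n-Bu4NF/AcOH in THF removes the three silyl groups to give the free triol prenyl ether F3. This is heated in EtOH/H2O 4:1 at 130 °C in a sealed tube, where the water-accelerated Claisen rearrangement known for 2-oxygenated 4-prenyloxyarenes runs at a lower temperature. The route is rejoined at 22.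
3. Step 7.
   - What may go wrong: the lithium alkoxide may trigger oxygen-to-oxygen silyl migration, the electron-rich epoxide may rearrange to the aldehyde, or the base may metalate the prenyl ether.
   - Fallback (the extra carbon enters as CO instead of a sulfur ylide): it sets out from 10. KN(SiMe3)2 and PhNTf2 in THF at −78 °C give the enol triflate F4. Carbonylation with Pd(OAc)2, 1,3-bis(diphenylphosphino)propane, CO (1 atm), MeOH and Et3N in DMF at 60 °C gives the methyl 2-arylacrylate F5. i-Bu2AlH in CH2Cl2 at −78 °C reduces it through a non-migrating aluminium alkoxide, and the route is rejoined at 12.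

**Further compounds**
F1 | step 11 | (2S)-3-[6-bromo-2-(3-methyl-3-triethylsilyloxybutyl)-3-(triisopropylsilyloxy)phenoxy]-2-[4-(3-methylbut-2-enyloxy)-2-(triisopropylsilyloxy)phenyl]propan-1-ol | CC(C)=CCOc1ccc([C@@H](CO)COc2c(Br)ccc(O[Si](C(C)C)(C(C)C)C(C)C)c2CCC(C)(C)O[Si](CC)(CC)CC)c(O[Si](C(C)C)(C(C)C)C(C)C)c1
F2 | step 11 | (R)-primary iodide derived from F1 (CH2OH replaced by CH2I) | CC(C)=CCOc1ccc([C@@H](CI)COc2c(Br)ccc(O[Si](C(C)C)(C(C)C)C(C)C)c2CCC(C)(C)O[Si](CC)(CC)CC)c(O[Si](C(C)C)(C(C)C)C(C)C)c1
F3 | step 12 | (3R)-3-[2-hydroxy-4-(3-methylbut-2-enyloxy)phenyl]-8-(3-hydroxy-3-methylbutyl)chroman-7-ol | CC(C)=CCOc1ccc([C@@H]2COc3c(ccc(O)c3CCC(C)(C)O)C2)c(O)c1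
F4 | step 7 | 1-[4-(3-methylbut-2-enyloxy)-2-(triisopropylsilyloxy)phenyl]vinyl trifluoromethanesulfonate | C=C(OS(=O)(=O)C(F)(F)F)c1ccc(OCC=C(C)C)cc1O[Si](C(C)C)(C(C)C)C(C)C
F5 | step 7 | methyl 2-[4-(3-methylbut-2-enyloxy)-2-(triisopropylsilyloxy)phenyl]acrylate | C=C(C(=O)OC)c1ccc(OCC=C(C)C)cc1O[Si](C(C)C)(C(C)C)C(C)C
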